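Readings and results were computed for substances that don't exist, and the scatter is random.

| flask | substrate | coupling partner | other conformer | remark | time |
|---|---|---|---|---|---|
| red | 5 mM | 13 mM | 1 mM | run made earlier |  |
| green | 7.5 mM | 13 mM | 1 mM | run made earlier |  |
| grey | 10 mM | 20 mM | 1 mM | run made earlier |  |
| flask | 10 mM | 13.0 mM | 1.00 mM |  | 15 d |

| run | time / d | target / % | isomer of the product A / % |
|---|---|---|---|
| red | 2.50 | 29.1 | 16.9 |
| red | 6.00 | 28.9 | 16.4 |
| red | 12.0 | 29.2 | 16.6 |
| red | 20.0 | 28.2 | 16.6 |
| green | 1.25 | 30.4 | 12.4 |
| green | 3.00 | 30.1 | 12.7 |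
| green | 8.00 | 31.1 | 13.1 |
| green | 20.0 | 30.3 | 12.6 |
| grey | 5.00 | 31.1 | 9.9 |
| grey | 10.0 | 31.6 | 11.2 |
| grey | 15.0 | 30.5 | 9.2 |
| grey | 20.0 | 30.8 | 10.2 |

(readings scatter by 0.5 percentage points)

* share of target in target plus isomer of the product A at 4.0 min
* share of target in target plus isomer of the product A at 15 d

- the earlier runs were read with a standard deviation of 0.5 percentage points

- Late on, your hunch is that the flask copies the grey run, but grey had more coupling partner, 20 mM against 13.0 mM, so I reckon from red and green, which match the flask in partner.
- Their readings show no trend with time beyond a scatter of 0.5 points, so you can average them: target over isomer of the product A reads 1.74 in the red run and 2.40 in the green run.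
- Go to logarithms: that ratio climbs 0.140 powers of ten while substrate over other conformer climbs 0.176.
- Their quotient, 0.799, is the charge exponent: powers of ten of late ratio gained per power of ten of charge ratio, with coupling partner held at 13 mM and other conformer at 1 mM.
- Stepping from green to the flask gives a ratio of 3.02, so my late share is 75.1 %.
- The green run's opening reading at 1.25 d comes far later than 4.0 min, so for the early share I suppose that both conformers couple equally fast, a selectivity factor of one, which gives the substrate's part of the charge, 90.9 %.
- The forecast said 73 % (35 % to 93 %) early and 75.6 % (73.5 % to 77.5 %) late, citing “the relative rates of the two conformers, which the runs never sampled”, and its early number sits below mine.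

    substrate ⇌ other conformer (K = 0.140, k = 6.70 × 10⁻⁶ s⁻¹)
    substrate + coupling partner → target (k = 0.0250 M⁻¹ s⁻¹)
    coupling partner + other conformer → isomer of the product A (k = 0.0310 M⁻¹ s⁻¹)
    2 coupling partner → homo dimer (k = 0.00370 M⁻¹ s⁻¹)
    target ⇌ isomer of the product B (K = 1.90, k = 5.70 × 10⁻⁵ s⁻¹)
    other conformer → decomposition product (k = 2.50 × 10⁻⁸ s⁻¹)

- The flask gives 89.0 % at 4.0 min and 74.0 % at 15 d. Target in the flask peaks at 46.8 % at 0.0876 d and stands at 28.4 % at 15.0 d. Now carry the exponent to the neighbouring flask with 40 mM of substrate: its charge ratio gains 0.602 powers of ten, so the flask's late ratio of 2.84 gains 0.481 and becomes 8.61, a share of 89.6 %; that neighbour's simulated share at 15 d is 90.3 %.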